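**Strategy**

Ring B (C6–C11, target numbering) is never closed as a six-membered ring. It is contracted out of an eight-membered α-acyl lactone in which an ester C(=O)–O unit is spliced between the spiro carbon C6 and C11: iodide cleaves the O–C11 bond, CO2 leaves, and the ring A enolate so unmasked at C6 (alpha to the C5 carbonyl) attacks C11. This one operation forges the spiro stereocentre beside the gem-dimethyl carbon and leaves the C8=C9 alkene, on which chloride and bromide are then placed trans-diaxially. The lactone comes from an enantiospecific bromonium cyclization (ring A, C2–Br) followed by ring-closing metathesis.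

Key step: step 8

Assumption: atom numbers in the Why lines are those of the target (ring A C1–C5, spiro C6, ring B C7–C11); ring B is taken to prefer the conformation with C5 axial and C1 equatorial at the spiro centre, which underlies the face selectivities of steps 10–12.

**Route**

Step 1
Reactants: 1 3-methylbut-2-en-1-ol (prenol)
Product: 2 (2R)-2-bromo-3-chloro-3-methylbutan-1-ol
Conditions: NBS, ClTi(OiPr)3, chiral tridentate Schiff-base diol ligand (20 mol%), hexanes, −20 °C
Reagents that add atoms: N-bromosuccinimide O=C1CCC(=O)N1Br; chlorotitanium triisopropoxide CC(C)O[Ti](Cl)(OC(C)C)OC(C)C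
Why: Catalytic enantioselective bromochlorination of an allylic alcohol, in which the titanium-bound alkoxide is brominated on one enantioface under control of the chiral ligand and chloride is delivered anti to the distal tertiary carbon, should set the C–Br stereocentre as (R).

Step 2
Reactants: 2 (2R)-2-bromo-3-chloro-3-methylbutan-1-ol
Product: 3 (2R)-2-bromo-3-chloro-3-methylbutyl trifluoromethanesulfonate
Conditions: Tf2O, 2,6-lutidine, CH2Cl2, −78 °C
Reagents that add atoms: trifluoromethanesulfonic anhydride O=S(=O)(OS(=O)(=O)C(F)(F)F)C(F)(F)F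
Why: O-sulfonylation of the primary alcohol should give the alkylating agent without touching the stereocentre.

Step 3
Reactants: 4 2,2,6-trimethyl-4H-1,3-dioxin-4-one; 5 3-methylbut-3-en-1-ol
Product: 6 3-methylbut-3-en-1-yl 3-oxobutanoate
Conditions: xylenes, 130 °C, distillation of acetone
Reagents that add atoms: none
Why: Thermal retro-[4+2] cleavage of the dioxinone releases acetylketene, which the alcohol traps (acetoacetylation).

Step 4
Reactants: 6 3-methylbut-3-en-1-yl 3-oxobutanoate; 7 allyl bromide
Product: 8 3-methylbut-3-en-1-yl 2-acetylpent-4-enoate (racemic)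
Conditions: K2CO3, acetone, 56 °C
Reagents that add atoms: none
Why: Mono-C-alkylation of the β-keto ester at its doubly activated carbon with a reactive allylic halide.

Step 5
Reactants: 8 3-methylbut-3-en-1-yl 2-acetylpent-4-enoate; 3 (2R)-2-bromo-3-chloro-3-methylbutyl trifluoromethanesulfonate
Product: 10 3-methylbut-3-en-1-yl (6R)-6-bromo-7-chloro-7-methyl-3-oxo-2-(prop-2-en-1-yl)octanoate (C2 epimers), via dilithium dianion 9 (not isolated)
Conditions: LiN(iPr)2 (2.2 equiv), THF, −78 → 0 °C; then 3, −78 → −30 °C
Reagents that add atoms: none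
Why: γ-Alkylation of a β-keto ester dianion, whose terminal carbanion should displace the primary triflate by SN2 at low temperature faster than it eliminates, leaving the C–Br stereocentre untouched.

Step 6
Reactants: 10 3-methylbut-3-en-1-yl (6R)-6-bromo-7-chloro-7-methyl-3-oxo-2-(prop-2-en-1-yl)octanoate
Product: 12 3-methylbut-3-en-1-yl (1R,3R)-3-bromo-2,2-dimethyl-6-oxo-1-(prop-2-en-1-yl)cyclohexane-1-carboxylate (major C1 epimer drawn; both epimers are carried on), via bromonium chloride 11 (not isolated)
Conditions: (CF3)2CHOH, 2,6-di-tert-butyl-4-methylpyridine (1.1 equiv), 0 → 23 °C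
Reagents that add atoms: none
Why: Bromine-assisted ionization of the tertiary chloride gives bromonium 11 with retention at the C–Br carbon, and the β-keto ester enol attacks its tertiary carbon through a chair transition state with Br equatorial (bromonium-initiated cation–olefin cyclization), forging the C1–C6 bond between two quaternary carbons and fixing C2 as (R); the C6 epimer ratio does not matter because C6 is re-set in step 8.

Step 7
Reactants: 12 3-methylbut-3-en-1-yl (1R,3R)-3-bromo-2,2-dimethyl-6-oxo-1-(prop-2-en-1-yl)cyclohexane-1-carboxylate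
Product: 13 (4R,6R,11Z)-4-bromo-5,5,11-trimethyl-8-oxaspiro[5.7]tridec-11-ene-1,7-dione (eight-membered lactone spiro-fused to ring A)
Conditions: second-generation Grubbs catalyst RuCl2(=CHPh)(PCy3)(H2IMes) (10 mol%), toluene (1 mM), 80 °C
Reagents that add atoms: none
Why: Ring-closing olefin metathesis between the allyl group and the 1,1-disubstituted alkene of the ester, helped by the quaternary carbon (gem-disubstituent effect) and driven by loss of ethene, should give the medium-ring lactone with the (Z) trisubstituted alkene that the ring enforces.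

Step 8
Reactants: 13 (4R,6R,11Z)-4-bromo-5,5,11-trimethyl-8-oxaspiro[5.7]tridec-11-ene-1,7-dione
Product: 16 (4R,6R)-4-bromo-5,5,9-trimethylspiro[5.5]undec-8-en-1-one, via iodo carboxylate 14 (not isolated), via iodo enolate 15 (not isolated)
Conditions: LiI (4 equiv), DMF (5 mM), 120 °C
Reagents that add atoms: none
Why: Iodide opens the strained lactone by SN2 at the O–CH2 carbon (C11) to give ω-iodo β-keto carboxylate 14, which loses CO2 to the regiodefined, fully substituted lithium enolate 15, whose C6 then displaces iodide. The closest known reaction type is the halide-induced decarboxylative ring contraction of α-acyl lactones to cycloalkyl ketones, a Krapcho-type dealkylative decarboxylation with internal C-alkylation. Ring B is closed in 6-exo-tet mode at C6–C11, so the eight-membered lactone ring becomes the six-membered carbocycle by loss of its C(=O)–O unit. The spiro stereocentre is controlled by ring A: the new bond enters axially on the enolate face anti to the axial methyl of C1 and 1,3-syn to the axial H (not the Br) of C2, so C11 ends trans and C7 cis to bromine. The step needs C- over O-alkylation, which the medium ring required for O-alkylation should secure, and alkylation ahead of protonation, which dry conditions and the (Z)-alkene tether should favour. Both C6 epimers of 13 converge on the same enolate.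

Step 9
Reactants: 16 (4R,6R)-4-bromo-5,5,9-trimethylspiro[5.5]undec-8-en-1-one
Product: 17 (6S,8R)-8-bromo-3,7,7-trimethyl-11-methylidenespiro[5.5]undec-2-ene
Conditions: Ph3PCH3Br, KOtBu, toluene, 90 °C
Reagents that add atoms: methylidenetriphenylphosphorane C=P(c1ccccc1)(c1ccccc1)c1ccccc1
Why: Wittig methylenation under the forcing conditions used for hindered ketones should install the exocyclic alkene; the equatorial neopentyl bromide has no antiperiplanar hydrogen and should resist E2.

Step 10
Reactants: 17 (6S,8R)-8-bromo-3,7,7-trimethyl-11-methylidenespiro[5.5]undec-2-ene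
Product: 18 (2S,3R,6S,8R)-8-bromo-2,3-epoxy-3,7,7-trimethyl-11-methylidenespiro[5.5]undecane (oxirane oxygen cis to the gem-dimethyl carbon)
Conditions: mCPBA (1.05 equiv), NaHCO3, CH2Cl2, −20 °C
Reagents that add atoms: 3-chloroperoxybenzoic acid OOC(=O)c1cccc(Cl)c1
Why: Prilezhaev epoxidation should take the trisubstituted C8=C9 alkene ahead of the hindered 1,1-disubstituted methylidene and approach anti to the axial C5 methylidene that covers the other face, placing oxygen cis to C1 and setting the C9–O configuration.

Step 11
Reactants: 18 (2S,3R,6S,8R)-8-bromo-2,3-epoxy-3,7,7-trimethyl-11-methylidenespiro[5.5]undecane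
Product: 19 (2R,3R,6S,8R)-8-bromo-2-chloro-3,7,7-trimethyl-11-methylidenespiro[5.5]undecan-3-ol
Conditions: LiCl, AcOH, THF, 23 °C
Reagents that add atoms: lithium chloride [Li+].[Cl-]
Why: SN2 opening of the oxirane under mild acid should follow the Fürst–Plattner rule in the conformationally biased ring, chloride entering axially at the secondary carbon C8 anti to oxygen, which gives the trans-diaxial chlorohydrin and sets C8 as (R).

Step 12
Reactants: 19 (2R,3R,6S,8R)-8-bromo-2-chloro-3,7,7-trimethyl-11-methylidenespiro[5.5]undecan-3-ol
Product: 21 (2R,6S,8R,9R)-2,9-dibromo-8-chloro-1,1,9-trimethyl-5-methylidenespiro[5.5]undecane (target), via chloronium bromide 20 (not isolated)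
Conditions: Me2C=C(Br)NMe2 (1.5 equiv), CH2Cl2, 0 °C
Reagents that add atoms: 1-bromo-N,N,2-trimethylprop-1-en-1-amine CC(C)=C(Br)N(C)C
Why: Neutral activation of the tertiary alcohol by the α-bromoenamine and ionization assisted by the antiperiplanar chlorine should give chloronium 20, which bromide opens at the tertiary carbon C9 anti to chlorine, so that bromine takes the place of oxygen with net retention (trans-diaxial dihalide) and no free HBr reaches the methylidene group.

**Compound list**

1 | 3-methylbut-2-en-1-ol (prenol) | CC(C)=CCO | starting material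
2 | (2R)-2-bromo-3-chloro-3-methylbutan-1-ol | OC[C@@H](Br)C(C)(C)Cl | intermediate
3 | (2R)-2-bromo-3-chloro-3-methylbutyl trifluoromethanesulfonate | FC(F)(F)S(=O)(=O)OC[C@@H](Br)C(C)(C)Cl | intermediate
4 | 2,2,6-trimethyl-4H-1,3-dioxin-4-one | CC1=CC(=O)OC(C)(C)O1 | starting material
5 | 3-methylbut-3-en-1-ol | CC(=C)CCO | starting material
6 | 3-methylbut-3-en-1-yl 3-oxobutanoate | CC(=O)CC(=O)OCCC(C)=C | intermediate
7 | allyl bromide (3-bromoprop-1-ene) | C=CCBr | starting material
8 | 3-methylbut-3-en-1-yl 2-acetylpent-4-enoate (racemic) | CC(=O)C(CC=C)C(=O)OCCC(C)=C | intermediate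
9 | dilithium dianion of 8 (not isolated) | [Li+].[Li+].[CH2-]C(=O)[C-](CC=C)C(=O)OCCC(C)=C | intermediate
10 | 3-methylbut-3-en-1-yl (6R)-6-bromo-7-chloro-7-methyl-3-oxo-2-(prop-2-en-1-yl)octanoate (C2 epimers) | C=CCC(C(=O)OCCC(C)=C)C(=O)CC[C@@H](Br)C(C)(C)Cl | intermediate
11 | bromonium chloride from 10, bromine bridging the former CHBr and CCl carbons (not isolated) | C=CCC(C(=O)OCCC(C)=C)C(=O)CC[C@H]1[Br+]C1(C)C.[Cl-] | intermediate
12 | 3-methylbut-3-en-1-yl (1R,3R)-3-bromo-2,2-dimethyl-6-oxo-1-(prop-2-en-1-yl)cyclohexane-1-carboxylate (major C1 epimer) | O=C1CC[C@@H](Br)C(C)(C)[C@@]1(CC=C)C(=O)OCCC(C)=C | intermediate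
13 | (4R,6R,11Z)-4-bromo-5,5,11-trimethyl-8-oxaspiro[5.7]tridec-11-ene-1,7-dione | O=C1CC[C@@H](Br)C(C)(C)[C@]12C/C=C(/C)CCOC2=O | intermediate
14 | lithium (1R,3R)-3-bromo-1-[(2Z)-5-iodo-3-methylpent-2-en-1-yl]-2,2-dimethyl-6-oxocyclohexane-1-carboxylate (not isolated) | [Li+].[O-]C(=O)[C@@]1(C/C=C(/C)CCI)C(=O)CC[C@@H](Br)C1(C)C | intermediate
15 | lithium (4R)-4-bromo-2-[(2Z)-5-iodo-3-methylpent-2-en-1-yl]-3,3-dimethylcyclohex-1-en-1-olate (not isolated) | [Li+].[O-]C1=C(C/C=C(/C)CCI)C(C)(C)[C@H](Br)CC1 | intermediate
16 | (4R,6R)-4-bromo-5,5,9-trimethylspiro[5.5]undec-8-en-1-one | O=C1CC[C@@H](Br)C(C)(C)[C@]12CCC(C)=CC2 | intermediate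
17 | (6S,8R)-8-bromo-3,7,7-trimethyl-11-methylidenespiro[5.5]undec-2-ene | C=C1CC[C@@H](Br)C(C)(C)[C@]12CCC(C)=CC2 | intermediate
18 | (2S,3R,6S,8R)-8-bromo-2,3-epoxy-3,7,7-trimethyl-11-methylidenespiro[5.5]undecane | C=C1CC[C@@H](Br)C(C)(C)[C@]12CC[C@@]3(C)O[C@H]3C2 | intermediate
19 | (2R,3R,6S,8R)-8-bromo-2-chloro-3,7,7-trimethyl-11-methylidenespiro[5.5]undecan-3-ol | C=C1CC[C@@H](Br)C(C)(C)[C@]12CC[C@@](C)(O)[C@H](Cl)C2 | intermediate
20 | chloronium bromide from 19, chlorine bridging C8 and C9 on the face of the former C–Cl bond (not isolated) | C=C1CC[C@@H](Br)C(C)(C)[C@]12CC[C@]3(C)[Cl+][C@@H]3C2.[Br-] | intermediate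
21 | (2R,6S,8R,9R)-2,9-dibromo-8-chloro-1,1,9-trimethyl-5-methylidenespiro[5.5]undecane | C=C1CC[C@@H](Br)C(C)(C)[C@]12CC[C@@](C)(Br)[C@H](Cl)C2 | target

**Step count**

Total steps: 12. Longest linear sequence: 10 steps (4 and 5 to 21 through steps 3–12; equally 1 to 21 through steps 1, 2 and 5–12).

**Steps most likely to fail**

Step 8 (key step). The hindered, fully substituted enolate may be protonated, O-alkylated or lost to elimination of the iodide before the C6–C11 bond forms. The fallback sets out from 13 and separates the two events. LiI in wet DMF at 100 °C should open the lactone and decarboxylate with protonation to give (4R)-4-bromo-2-[(2Z)-5-iodo-3-methylpent-2-en-1-yl]-3,3-dimethylcyclohexan-1-one F1. KOtBu in tBuOH/THF should then close ring B through the thermodynamic, more substituted enolate (classical spiroalkylation, with the same axial approach to ring A). This returns to the route at 16.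

Step 7. Intermolecular metathesis (oligomerization) may outrun closure of the strained eight-membered ring at the congested quaternary centre. The fallback sets out from 10 and inverts the order of ring formation. Metathesis on the acyclic, enolizable keto ester with the same ruthenium catalyst should give 3-[(4R)-4-bromo-5-chloro-5-methylhexanoyl]-6-methyl-3,4,7,8-tetrahydro-2H-oxocin-2-one F2, (5Z) alkene. The enol of F2 should then undergo the bromonium spirocyclization in (CF3)2CHOH with 2,6-di-tert-butyl-4-methylpyridine. This returns to the route at 13.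

Step 11. Regiocontrol may be lost if chloride opens the oxirane at the tertiary carbon C9 through a carbocation-like transition state. The fallback sets out from 17 and avoids the epoxide. Direct anti bromochlorination of the C8=C9 alkene with benzyltrimethylammonium dichlorobromate (CH2Cl2, −40 °C) should form the bromonium on the face anti to the axial C5 carbon and open it trans-diaxially with chloride at C8. It arrives at 21 and makes no new compound (F0).

**Further compounds**

F1 | step 8 | (4R)-4-bromo-2-[(2Z)-5-iodo-3-methylpent-2-en-1-yl]-3,3-dimethylcyclohexan-1-one | O=C1CC[C@@H](Br)C(C)(C)C1C/C=C(/C)CCI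
F2 | step 7 | (5Z)-3-[(4R)-4-bromo-5-chloro-5-methylhexanoyl]-6-methyl-3,4,7,8-tetrahydro-2H-oxocin-2-one | O=C1OCC/C(C)=C\CC1C(=O)CC[C@@H](Br)C(C)(C)Cl
F0 | step 11 | none | none
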